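## Retrosynthetic overview

1. The target is cut into two C15 halves at the central tail-to-tail allyl–allyl bond (side-chain C5'–C6'): lithiated (2E,6E)-farnesyl phenyl sulfone 23 plus ring allylic bromide 20, followed by Pd-catalysed reductive desulfonylation.
2. The (E)-trisubstituted alkene next to the ring comes from Zr-catalysed carboalumination/hydroxymethylation of alkyne 16. Alkyne 16 comes from the trans-fused bicyclic δ-lactone 13 (lactol, Ohira–Bestmann); the lactone is a temporary ring tying the C1 oxygen to side-chain carbon C3'.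
3. Key disconnection: ring bond C3–C4 (C3 = quaternary C(CH3)2, C4 = CH2). The cyclohexane is closed on the monocyclic lactone aldehyde 10 by an iron-hydride hydrogen-atom-transfer radical cyclization onto a tosylhydrazone whose nitrogen is then expelled.
4. Enabling feature: ring C3 is a gem-dimethyl quaternary carbon bonded to the unsubstituted ring methylene C4. This is the retron of an isopropenyl group that accepts H• (second methyl plus tertiary radical) and of a C=N acceptor carbon that is stripped back to CH2. The trans C1–O/C2–side-chain pair is the retron of anti opening of an (E)-trisubstituted epoxide (Shi epoxidation, isopropenyl cuprate).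
5. Order of ring formation: oxirane (step 3), then δ-lactone (step 4, temporary), then cyclohexane (step 7). The lactone is opened in steps 8–9 and no ring is formed after step 7.

Key step: step 7

Remark: ring atoms are numbered from the carbinol carbon (C1 = C(OH)CH3, C2 = CH with the side chain, C3 = C(CH3)2, C4–C6 = CH2) and side-chain atoms C1'–C17' from the ring; 11 (E/Z), 12 (epimers at the N-bearing carbon), 14 (anomers) and 24 (epimers at the sulfonyl carbon) are expected as mixtures that converge, so those positions carry no descriptor.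

## Route

Step 1
Reactants: 1 tert-butyldimethyl(pent-4-yn-1-yloxy)silane
Product: 3 (E)-tert-butyl[(5-iodo-4-methylpent-4-en-1-yl)oxy]dimethylsilane, via alkenylalane 2 (not isolated)
Conditions: AlMe3 (2.5 equiv), Cp2ZrCl2 (0.25 equiv), CH2Cl2, 0 °C to rt; then I2, THF, −30 to 0 °C
Reagents that add atoms: trimethylaluminium, C[Al](C)C; iodine, II
Why: Zirconium-catalysed (Negishi) carboalumination adds CH3–Al syn across the terminal alkyne with the methyl on the internal carbon, and iodinolysis of the alkenyl–Al bond with retention should give the (E)-iodide that fixes the later cis relation of the C1 methyl and the side chain.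

Step 2
Reactants: 3 (E)-tert-butyl[(5-iodo-4-methylpent-4-en-1-yl)oxy]dimethylsilane; 4 (3-ethoxy-3-oxopropyl)zinc bromide
Product: 5 ethyl (4E)-8-[(tert-butyldimethylsilyl)oxy]-5-methyloct-4-enoate
Conditions: Pd(PPh3)4 (5 mol %), THF/DMA, 40 °C
Reagents that add atoms: none
Why: Negishi cross-coupling of an alkenyl iodide with a zinc homoenolate proceeds with retention of alkene geometry and tolerates the ester, so the three-carbon arm (future C1'–C3') is attached without eroding the (E)-alkene.

Step 3
Reactants: 5 ethyl (4E)-8-[(tert-butyldimethylsilyl)oxy]-5-methyloct-4-enoate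
Product: 6 ethyl 3-[(2S,3S)-3-{3-[(tert-butyldimethylsilyl)oxy]propyl}-3-methyloxiran-2-yl]propanoate
Conditions: ent-Shi ketone (1,2:4,5-di-O-isopropylidene-β-L-erythro-2,3-hexodiulo-2,6-pyranose, 30 mol %), KHSO5 (as Oxone, 2KHSO5·KHSO4·K2SO4), K2CO3, Bu4NHSO4, aq. Na2B4O7 buffer, MeCN/CH2(OMe)2, 0 °C
Reagents that add atoms: potassium peroxymonosulfate, [K+].[O-]S(=O)(=O)OO
Why: Shi epoxidation of an unfunctionalized (E)-trisubstituted alkene through the spiro dioxirane transition state should set the absolute configuration of both future ring stereocentres (C1 directly, C2 after inversion); the L-fructose-derived ketone is chosen because the D-fructose-derived one is expected to give the (R,R)-epoxide.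

Step 4
Reactants: 6 ethyl 3-[(2S,3S)-3-{3-[(tert-butyldimethylsilyl)oxy]propyl}-3-methyloxiran-2-yl]propanoate
Product: 8 (5S,6S)-6-{3-[(tert-butyldimethylsilyl)oxy]propyl}-6-methyl-5-(prop-1-en-2-yl)oxan-2-one, via hydroxy ester 7 (not isolated)
Conditions: isopropenylMgBr (4 equiv), CuBr·SMe2 (2 equiv), THF, −40 °C; BF3·OEt2 (2 equiv), then 6, −78 °C; aq. NH4Cl/NH3 work-up; crude in toluene, PPTS (cat.), 80 °C
Reagents that add atoms: isopropenylmagnesium bromide, CC(=C)[Mg]Br
Why: BF3-assisted organocuprate opening of a trisubstituted epoxide is an SN2 reaction at the less substituted carbon with inversion, which should turn the (S,S)-epoxide into the anti arrangement that becomes the trans C1–O/C2–side-chain relation, and acid-catalysed lactonisation then ties the tertiary alcohol and the ester arm into a δ-lactone that protects the alcohol and holds the two future ring tethers gauche and equatorial.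

Step 5
Reactants: 8 (5S,6S)-6-{3-[(tert-butyldimethylsilyl)oxy]propyl}-6-methyl-5-(prop-1-en-2-yl)oxan-2-one
Product: 9 (5S,6S)-6-(3-hydroxypropyl)-6-methyl-5-(prop-1-en-2-yl)oxan-2-one
Conditions: HF·pyridine, pyridine, THF, 0 °C to rt
Reagents that add atoms: none
Why: Buffered fluoride desilylation should cleave the primary silyl ether without touching the lactone or the 1,1-disubstituted alkene.

Step 6
Reactants: 9 (5S,6S)-6-(3-hydroxypropyl)-6-methyl-5-(prop-1-en-2-yl)oxan-2-one
Product: 10 3-[(2S,3S)-2-methyl-6-oxo-3-(prop-1-en-2-yl)oxan-2-yl]propanal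
Conditions: Dess–Martin periodinane, NaHCO3, CH2Cl2, rt
Reagents that add atoms: none
Why: Dess–Martin oxidation should convert the primary alcohol into the aldehyde under neutral conditions that leave the lactone, the alkene and both stereocentres untouched.

Step 7
Reactants: 10 3-[(2S,3S)-2-methyl-6-oxo-3-(prop-1-en-2-yl)oxan-2-yl]propanal
Product: 13 (4aS,8aS)-5,5,8a-trimethyloctahydro-2H-chromen-2-one, via tosylhydrazone 11 (not isolated), via cyclized tosylhydrazine 12 (not isolated)
Conditions: TsNHNH2 (1.05 equiv), THF/EtOH, rt; then Fe(acac)3 (0.5 equiv), PhSiH3 (2.5 equiv, slow addition), EtOH/THF, 50 °C, high dilution; then Et3N, MeOH, 65 °C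
Reagents that add atoms: none
Why: Condensation gives the N-tosylhydrazone; an iron hydride formed from Fe(acac)3 and PhSiH3 transfers a hydrogen atom to the CH2 terminus of the isopropenyl group (Markovnikov MHAT), which creates the second methyl group and a tertiary radical at the future C3, this radical adds to the hydrazone carbon (future C4), the hydrazinyl radical is reduced and protonated, and warming with base expels p-toluenesulfinate and N2 from the N-alkyl-N'-tosylhydrazine (the fragmentation known from tosylhydrazone reductions), so that C4 ends as an unsubstituted CH2. The closest known reaction types are the iron-mediated MHAT hydromethylation of alkenes with formaldehyde sulfonylhydrazones, which forms quaternary C–CH3 bonds tracelessly, and the MHAT-triggered intramolecular alkene–hydrazone radical cyclization; both are combined here on one substrate. The cyclohexane is closed in the 6-exo-trig mode on the C=N bond through a chair-like transition state in which the radical-bearing group and the three-carbon tether are both equatorial and gauche on the δ-lactone, which should lead to the trans-fused bicycle. No stereocentre is created (C3 carries two methyls, C4 becomes CH2), the two existing centres are not epimerizable under these conditions, and both hydrazone isomers converge on one product. The step needs chemoselective hydrogen-atom transfer, secured because the isopropenyl group is the only alkene present at this stage (the polyene is attached later), and it needs cyclization to outrun reduction of the tertiary radical, secured by the pre-organized tethers, slow silane addition and the high rate of radical addition to sulfonylhydrazone C=N bonds.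

Step 8
Reactants: 13 (4aS,8aS)-5,5,8a-trimethyloctahydro-2H-chromen-2-one
Product: 14 (4aS,8aS)-5,5,8a-trimethyloctahydro-2H-chromen-2-ol
Conditions: i-Bu2AlH (1.1 equiv), CH2Cl2, −78 °C; aq. potassium sodium tartrate work-up
Reagents that add atoms: none
Why: Partial reduction of a lactone with one equivalent of i-Bu2AlH at low temperature should stop at the aluminium hemiacetal and give the lactol, the masked side-chain aldehyde.

Step 9
Reactants: 14 (4aS,8aS)-5,5,8a-trimethyloctahydro-2H-chromen-2-ol
Product: 16 (1S,2S)-2-(but-3-yn-1-yl)-1,3,3-trimethylcyclohexan-1-ol, via hydroxy aldehyde 15 (not isolated)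
Conditions: dimethyl (1-diazo-2-oxopropyl)phosphonate, K2CO3, MeOH, rt to 40 °C
Reagents that add atoms: dimethyl (1-diazo-2-oxopropyl)phosphonate, COP(=O)(OC)C(=[N+]=[N-])C(C)=O
Why: Ohira–Bestmann (Seyferth–Gilbert) homologation acts on the open hydroxy-aldehyde tautomer of the lactol and should convert CHO into C≡CH under mild carbonate conditions that leave the tertiary alcohol and both stereocentres unchanged.

Step 10
Reactants: 16 (1S,2S)-2-(but-3-yn-1-yl)-1,3,3-trimethylcyclohexan-1-ol
Product: 19 (1S,2S)-2-[(3E)-5-hydroxy-3-methylpent-3-en-1-yl]-1,3,3-trimethylcyclohexan-1-ol, via alkenylalane 17 (not isolated), via lithium alanate 18 (not isolated)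
Conditions: AlMe3 (3.5 equiv), Cp2ZrCl2 (0.5 equiv), CH2Cl2, 0 °C to rt; then n-BuLi, THF/hexane, −78 °C; (CH2O)n, −78 °C to rt
Reagents that add atoms: trimethylaluminium, C[Al](C)C; paraformaldehyde (formaldehyde), C=O
Why: Zirconium-catalysed (Negishi) carboalumination adds CH3–Al syn to the terminal alkyne with the methyl on the internal carbon, and hydroxymethylation of the derived alanate with retention should give the (E)-trisubstituted allylic alcohol as a single isomer, the tertiary alcohol being carried as its aluminium alkoxide.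

Step 11
Reactants: 19 (1S,2S)-2-[(3E)-5-hydroxy-3-methylpent-3-en-1-yl]-1,3,3-trimethylcyclohexan-1-ol
Product: 20 (1S,2S)-2-[(3E)-5-bromo-3-methylpent-3-en-1-yl]-1,3,3-trimethylcyclohexan-1-ol
Conditions: CBr4, PPh3, CH2Cl2, −30 to 0 °C
Reagents that add atoms: carbon tetrabromide, BrC(Br)(Br)Br
Why: Appel bromination converts the primary allylic alcohol by SN2 displacement of its oxyphosphonium, while the hindered tertiary alcohol should not react at low temperature.

Step 12
Reactants: 21 (2E,6E)-1-bromo-3,7,11-trimethyldodeca-2,6,10-triene (farnesyl bromide)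
Product: 22 {[(2E,6E)-3,7,11-trimethyldodeca-2,6,10-trien-1-yl]sulfonyl}benzene
Conditions: PhSO2Na, DMF, rt
Reagents that add atoms: sodium benzenesulfinate, [Na+].[O-]S(=O)c1ccccc1
Why: S-alkylation of the sulfinate anion by the primary allylic bromide (SN2) should give the allylic sulfone with the alkene geometry unchanged.

Step 13
Reactants: 20 (1S,2S)-2-[(3E)-5-bromo-3-methylpent-3-en-1-yl]-1,3,3-trimethylcyclohexan-1-ol; 22 {[(2E,6E)-3,7,11-trimethyldodeca-2,6,10-trien-1-yl]sulfonyl}benzene
Product: 24 (1S,2S)-1,3,3-trimethyl-2-[(3E,7E,11E)-3,8,12,16-tetramethyl-6-(phenylsulfonyl)heptadeca-3,7,11,15-tetraen-1-yl]cyclohexan-1-ol, via lithiated sulfone 23 (not isolated)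
Conditions: 22 (2.2 equiv), n-BuLi, THF/DMPU, −78 °C; then 20, −78 to −20 °C
Reagents that add atoms: none
Why: Alkylation of the α-sulfonyl allylic carbanion with a primary allylic bromide (Julia-type sulfone alkylation) should form the central tail-to-tail C–C bond at the α-carbon without touching either neighbouring trisubstituted alkene, one further equivalent of the anion being consumed by the free tertiary hydroxyl.

Step 14
Reactants: 24 (1S,2S)-1,3,3-trimethyl-2-[(3E,7E,11E)-3,8,12,16-tetramethyl-6-(phenylsulfonyl)heptadeca-3,7,11,15-tetraen-1-yl]cyclohexan-1-ol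
Product: 25 (1S,2S)-1,3,3-trimethyl-2-[(3E,7E,11E)-3,8,12,16-tetramethylheptadeca-3,7,11,15-tetraen-1-yl]cyclohexan-1-ol
Conditions: LiBHEt3 (excess), PdCl2(dppp) (5 mol %), THF, 0 °C to rt
Reagents that add atoms: none
Why: Palladium-catalysed hydride substitution of the allylic sulfone passes through a π-allylpalladium complex that takes hydride at the less substituted terminus, which should remove the sulfonyl group while keeping the position and (E)-geometry of the trisubstituted alkene.

## Compound list

1 | tert-butyldimethyl(pent-4-yn-1-yloxy)silane | C#CCCCO[Si](C)(C)C(C)(C)C | starting material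
2 | (E)-{5-[(tert-butyldimethylsilyl)oxy]-2-methylpent-1-en-1-yl}dimethylalane | C/C(=C\[Al](C)C)CCCO[Si](C)(C)C(C)(C)C | intermediate (not isolated)
3 | (E)-tert-butyl[(5-iodo-4-methylpent-4-en-1-yl)oxy]dimethylsilane | C/C(=C\I)CCCO[Si](C)(C)C(C)(C)C | intermediate
4 | (3-ethoxy-3-oxopropyl)zinc bromide | CCOC(=O)CC[Zn]Br | starting material
5 | ethyl (4E)-8-[(tert-butyldimethylsilyl)oxy]-5-methyloct-4-enoate | CCOC(=O)CC/C=C(\C)CCCO[Si](C)(C)C(C)(C)C | intermediate
6 | ethyl 3-[(2S,3S)-3-{3-[(tert-butyldimethylsilyl)oxy]propyl}-3-methyloxiran-2-yl]propanoate | CCOC(=O)CC[C@@H]1O[C@@]1(C)CCCO[Si](C)(C)C(C)(C)C | intermediate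
7 | ethyl (4S,5S)-8-[(tert-butyldimethylsilyl)oxy]-5-hydroxy-5-methyl-4-(prop-1-en-2-yl)octanoate | CCOC(=O)CC[C@H]([C@@](C)(O)CCCO[Si](C)(C)C(C)(C)C)C(C)=C | intermediate (not isolated)
8 | (5S,6S)-6-{3-[(tert-butyldimethylsilyl)oxy]propyl}-6-methyl-5-(prop-1-en-2-yl)oxan-2-one | O=C1CC[C@@H](C(C)=C)[C@](C)(CCCO[Si](C)(C)C(C)(C)C)O1 | intermediate
9 | (5S,6S)-6-(3-hydroxypropyl)-6-methyl-5-(prop-1-en-2-yl)oxan-2-one | O=C1CC[C@@H](C(C)=C)[C@](C)(CCCO)O1 | intermediate
10 | 3-[(2S,3S)-2-methyl-6-oxo-3-(prop-1-en-2-yl)oxan-2-yl]propanal | O=C1CC[C@@H](C(C)=C)[C@](C)(CCC=O)O1 | intermediate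
11 | N'-{3-[(2S,3S)-2-methyl-6-oxo-3-(prop-1-en-2-yl)oxan-2-yl]propylidene}-4-methylbenzenesulfonohydrazide | O=C1CC[C@@H](C(C)=C)[C@](C)(CCC=NNS(=O)(=O)c2ccc(C)cc2)O1 | intermediate (not isolated)
12 | N'-[(4aS,8aS)-5,5,8a-trimethyl-2-oxooctahydro-2H-chromen-6-yl]-4-methylbenzenesulfonohydrazide | O=C1CC[C@H]2C(C)(C)C(NNS(=O)(=O)c3ccc(C)cc3)CC[C@]2(C)O1 | intermediate (not isolated)
13 | (4aS,8aS)-5,5,8a-trimethyloctahydro-2H-chromen-2-one | O=C1CC[C@H]2C(C)(C)CCC[C@]2(C)O1 | intermediate
14 | (4aS,8aS)-5,5,8a-trimethyloctahydro-2H-chromen-2-ol | OC1CC[C@H]2C(C)(C)CCC[C@]2(C)O1 | intermediate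
15 | 3-[(1S,2S)-2-hydroxy-2,6,6-trimethylcyclohexyl]propanal | O=CCC[C@H]1C(C)(C)CCC[C@]1(C)O | intermediate (not isolated)
16 | (1S,2S)-2-(but-3-yn-1-yl)-1,3,3-trimethylcyclohexan-1-ol | C#CCC[C@H]1C(C)(C)CCC[C@]1(C)O | intermediate
17 | dimethylaluminium (1S,2S)-2-[(3E)-4-(dimethylalumanyl)-3-methylbut-3-en-1-yl]-1,3,3-trimethylcyclohexan-1-olate | C[Al](C)/C=C(\C)CC[C@H]1C(C)(C)CCC[C@]1(C)O[Al](C)C | intermediate (not isolated)
18 | lithium butyl{(1E)-4-[(1S,2S)-2-(dimethylalumanyloxy)-2,6,6-trimethylcyclohexyl]-2-methylbut-1-en-1-yl}dimethylaluminate | [Li+].CCCC[Al-](C)(C)/C=C(\C)CC[C@H]1C(C)(C)CCC[C@]1(C)O[Al](C)C | intermediate (not isolated)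
19 | (1S,2S)-2-[(3E)-5-hydroxy-3-methylpent-3-en-1-yl]-1,3,3-trimethylcyclohexan-1-ol | OC/C=C(\C)CC[C@H]1C(C)(C)CCC[C@]1(C)O | intermediate
20 | (1S,2S)-2-[(3E)-5-bromo-3-methylpent-3-en-1-yl]-1,3,3-trimethylcyclohexan-1-ol | BrC/C=C(\C)CC[C@H]1C(C)(C)CCC[C@]1(C)O | intermediate
21 | (2E,6E)-1-bromo-3,7,11-trimethyldodeca-2,6,10-triene | CC(C)=CCC/C(C)=C/CC/C(C)=C/CBr | starting material
22 | {[(2E,6E)-3,7,11-trimethyldodeca-2,6,10-trien-1-yl]sulfonyl}benzene | CC(C)=CCC/C(C)=C/CC/C(C)=C/CS(=O)(=O)c1ccccc1 | intermediate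
23 | [(2E,6E)-3,7,11-trimethyl-1-(phenylsulfonyl)dodeca-2,6,10-trien-1-yl]lithium | CC(C)=CCC/C(C)=C/CC/C(C)=C/C([Li])S(=O)(=O)c1ccccc1 | intermediate (not isolated)
24 | (1S,2S)-1,3,3-trimethyl-2-[(3E,7E,11E)-3,8,12,16-tetramethyl-6-(phenylsulfonyl)heptadeca-3,7,11,15-tetraen-1-yl]cyclohexan-1-ol | CC(C)=CCC/C(C)=C/CC/C(C)=C/C(C/C=C(\C)CC[C@H]1C(C)(C)CCC[C@]1(C)O)S(=O)(=O)c1ccccc1 | intermediate
25 | (1S,2S)-1,3,3-trimethyl-2-[(3E,7E,11E)-3,8,12,16-tetramethylheptadeca-3,7,11,15-tetraen-1-yl]cyclohexan-1-ol | CC(C)=CCC/C(C)=C/CC/C(C)=C/CC/C=C(\C)CC[C@H]1C(C)(C)CCC[C@]1(C)O | target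

## Step count and risks

Total step count: 14. Longest linear sequence: 13 (steps 1–11, 13, 14); step 12 is a one-step side branch.

Steps most likely to fail:

Step 7 (key step). What may go wrong: the tertiary radical is reduced by a second iron hydride before it reaches the C=N bond (net hydrogenation of the isopropenyl group), or loss of sulfinate and N2 from 12 stalls. The fallback forms the same bond by known organopalladium chemistry; it sets out from aldehyde 10 and returns at lactone 13. Aldehyde 10 would be converted with Tf2O and 2,6-di-tert-butyl-4-methylpyridine (CH2Cl2, 0 °C) into the enol triflate 3-[(2S,3S)-2-methyl-6-oxo-3-(prop-1-en-2-yl)oxan-2-yl]prop-1-en-1-yl trifluoromethanesulfonate F1 (either alkene isomer serves). A reductive 6-exo-trig Heck cyclization (Pd(OAc)2, PPh3, HCO2Na, Et4NCl, DMF, 80 °C) should add the alkenyl–palladium bond across the isopropenyl group. Formate reduction of the resulting neopentyl-type alkylpalladium, which has no β-hydrogen, should give (4aS,8aS)-5,5,8a-trimethyl-3,4,4a,5,8,8a-hexahydro-2H-chromen-2-one F2. Hydrogenation of its only alkene (H2, Pd/C, EtOAc) leads back to 13.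

Step 4. What may go wrong: Lewis-acid-induced rearrangement of the trisubstituted epoxide (hydride shift to a ketone) or participation of the ester carbonyl competes with the slow attack of the branched alkenyl cuprate on the hindered secondary carbon. The fallback uses the smallest carbon nucleophile and adds the third carbon later; it sets out from epoxide 6 and returns at hydroxy lactone 9. BF3-mediated alkynylation of 6 with lithium (trimethylsilyl)acetylide (THF, −78 °C; SN2 at the secondary carbon with inversion) should give ethyl (4S,5S)-8-[(tert-butyldimethylsilyl)oxy]-5-hydroxy-5-methyl-4-[(trimethylsilyl)ethynyl]octanoate F3. Lactonisation (PPTS, toluene, 80 °C) gives (5S,6S)-6-{3-[(tert-butyldimethylsilyl)oxy]propyl}-6-methyl-5-[(trimethylsilyl)ethynyl]oxan-2-one F4. Bu4NF (THF) removes both silyl groups to give (5S,6S)-5-ethynyl-6-(3-hydroxypropyl)-6-methyloxan-2-one F5. Gold-catalysed Markovnikov hydration ((Ph3P)AuNTf2 cat., aq. 1,4-dioxane, 60 °C) should give (5R,6S)-5-acetyl-6-(3-hydroxypropyl)-6-methyloxan-2-one F6; its trans arrangement on the lactone is expected to be the more stable one, so enolisation should do no harm. Wittig methylenation (Ph3P=CH2, THF, 0 °C) then gives 9.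

Step 9. What may go wrong: the lactol of a tertiary alcohol may stay closed, so that too little free aldehyde is offered to the diazophosphonate anion and the reagent decomposes first. The fallback replaces steps 8–10; it sets out from lactone 13 and returns at allylic alcohol 19. MeLi (1.05 equiv, THF, −78 °C) should open the lactone to 4-[(1S,2S)-2-hydroxy-2,6,6-trimethylcyclohexyl]butan-2-one F7. Horner–Wadsworth–Emmons olefination (triethyl phosphonoacetate, NaH, THF, reflux) should give mainly ethyl (2E)-5-[(1S,2S)-2-hydroxy-2,6,6-trimethylcyclohexyl]-3-methylpent-2-enoate F8, the (Z)-isomer to be removed by chromatography. Reduction with i-Bu2AlH (CH2Cl2, −78 °C) gives 19.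

## Further compounds

F1 | step 7 | 3-[(2S,3S)-2-methyl-6-oxo-3-(prop-1-en-2-yl)oxan-2-yl]prop-1-en-1-yl trifluoromethanesulfonate (E/Z mixture) | O=C1CC[C@@H](C(C)=C)[C@](C)(CC=COS(=O)(=O)C(F)(F)F)O1
F2 | step 7 | (4aS,8aS)-5,5,8a-trimethyl-3,4,4a,5,8,8a-hexahydro-2H-chromen-2-one | O=C1CC[C@H]2C(C)(C)C=CC[C@]2(C)O1
F3 | step 4 | ethyl (4S,5S)-8-[(tert-butyldimethylsilyl)oxy]-5-hydroxy-5-methyl-4-[(trimethylsilyl)ethynyl]octanoate | CCOC(=O)CC[C@H]([C@@](C)(O)CCCO[Si](C)(C)C(C)(C)C)C#C[Si](C)(C)C
F4 | step 4 | (5S,6S)-6-{3-[(tert-butyldimethylsilyl)oxy]propyl}-6-methyl-5-[(trimethylsilyl)ethynyl]oxan-2-one | O=C1CC[C@@H](C#C[Si](C)(C)C)[C@](C)(CCCO[Si](C)(C)C(C)(C)C)O1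
F5 | step 4 | (5S,6S)-5-ethynyl-6-(3-hydroxypropyl)-6-methyloxan-2-one | O=C1CC[C@@H](C#C)[C@](C)(CCCO)O1
F6 | step 4 | (5R,6S)-5-acetyl-6-(3-hydroxypropyl)-6-methyloxan-2-one | O=C1CC[C@@H](C(C)=O)[C@](C)(CCCO)O1
F7 | step 9 | 4-[(1S,2S)-2-hydroxy-2,6,6-trimethylcyclohexyl]butan-2-one | CC(=O)CC[C@H]1C(C)(C)CCC[C@]1(C)O
F8 | step 9 | ethyl (2E)-5-[(1S,2S)-2-hydroxy-2,6,6-trimethylcyclohexyl]-3-methylpent-2-enoate | CCOC(=O)/C=C(\C)CC[C@H]1C(C)(C)CCC[C@]1(C)O
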